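**Retrosynthetic overview** (atoms of acyclic precursors carry the locants they will have in the decalin)
1. The target is traced back to tert-butyl 6β,9β-dihydroxydrim-7-en-11-oate by ester acidolysis, 6-O-acylation and C12 allylic oxidation. C11 comes from α-face addition of a carboxyl anion equivalent to a C9 ketone, which puts the 9-OH β, cis to the C10 methyl.
2. The 6β-hydroxy-7-en-9-one comes from a bicyclic 6-formyl silyl enol ether by deformylative oxidation at C6, α-face reduction and Saegusa–Ito oxidation.
3. Enabling feature: in ring B (C5–C10) the C9 carbinol carbon is a latent ketone, so C7=C8–C9(OSi)=C10 can be a 2-silyloxydiene and C5=C6 an enal dienophile. C5 and C10 are already linked by the C1–C4 chain of ring A, so one intramolecular [4+2] makes C5–C10 and C6–C7 together.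
4. The achiral triene comes from Cu-catalysed 1,4-addition of a C2–C6 Grignard fragment to symmetrical 2,4-dimethylpenta-1,4-dien-3-one; enolate trapping fixes the enol ether geometry.
5. Ring order: no ring before the key step; rings A and B are closed together in step 10.

Key step: step 10

Remark on numbering: bicyclic compounds use drimane locants (ring A = C1–C5, C10; ring B = C5–C10; gem-dimethyl on C4; angular methyl on C10, β; C11 on C9; C12 on C8; α = face opposite the C10 methyl). All are trans-fused (5α-H, 10β-CH3).
Remark on the target: it is taken in the open 12-oxo-11-oic acid form drawn; equilibration with a cyclic lactol form would not change the route.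
Remark on the catalyst: the (R)-oxazaborolidine is assigned to the needed enal face by analogy with its intermolecular enal cycloadditions; the antipode is equally available if the sense proves opposite.

**Route**

Step 1
Reactants: 1 methacrolein; 2 isopropenylmagnesium bromide
Product: 3 2,4-dimethylpenta-1,4-dien-3-ol
Conditions: THF, −78 → 0 °C; aq NH4Cl
Reagents that add atoms: none
Why: Grignard 1,2-addition of the alkenylmagnesium reagent to the formyl carbon should give the divinyl carbinol.

Step 2
Reactants: 3 2,4-dimethylpenta-1,4-dien-3-ol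
Product: 4 2,4-dimethylpenta-1,4-dien-3-one
Conditions: activated MnO2, pentane/CH2Cl2, 23 °C; filtered solution used at once
Reagents that add atoms: none
Why: MnO2 oxidises the doubly allylic alcohol under neutral conditions (allylic alcohol oxidation), which suits the volatile, polymerisable cross-conjugated dienone.

Step 3
Reactants: 5 methyl 3,3-dimethylpent-4-enoate
Product: 6 methyl 3,3-dimethyl-4-oxobutanoate
Conditions: O3, CH2Cl2, −78 °C; then PPh3
Reagents that add atoms: ozone, [O-][O+]=O
Why: Ozonolysis with reductive work-up cleaves the only C=C bond to the α-quaternary aldehyde and leaves the ester untouched.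

Step 4
Reactants: 6 methyl 3,3-dimethyl-4-oxobutanoate
Product: 7 methyl (4E)-3,3-dimethyl-6-oxohex-4-enoate
Conditions: Ph3P=CHCHO, toluene, 90 °C
Reagents that add atoms: (triphenylphosphoranylidene)acetaldehyde, O=CC=P(c1ccccc1)(c1ccccc1)c1ccccc1
Why: The Wittig reaction of the non-enolisable aldehyde with the stabilised ylide should give the (E)-enal and brings in C6.

Step 5
Reactants: 7 methyl (4E)-3,3-dimethyl-6-oxohex-4-enoate
Product: 8 methyl (4E)-6,6-dimethoxy-3,3-dimethylhex-4-enoate
Conditions: HC(OMe)3, MeOH, pyridinium p-toluenesulfonate (cat.), 23 °C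
Reagents that add atoms: trimethyl orthoformate, COC(OC)OC
Why: Acid-catalysed acetalisation masks the enal for the later Grignard chemistry, and conjugate addition of methanol is hindered by the quaternary γ-carbon.

Step 6
Reactants: 8 methyl (4E)-6,6-dimethoxy-3,3-dimethylhex-4-enoate
Product: 9 (4E)-6,6-dimethoxy-3,3-dimethylhex-4-en-1-ol
Conditions: LiAlH4, Et2O, 0 °C
Reagents that add atoms: none
Why: Hydride reduction of the ester gives the primary alcohol while the acetal and the isolated alkene are inert.

Step 7
Reactants: 9 (4E)-6,6-dimethoxy-3,3-dimethylhex-4-en-1-ol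
Product: 10 (2E)-6-bromo-1,1-dimethoxy-4,4-dimethylhex-2-ene
Conditions: CBr4, PPh3, imidazole, CH2Cl2, 0 °C
Reagents that add atoms: carbon tetrabromide, BrC(Br)(Br)Br
Why: The Appel reaction converts the unhindered primary alcohol into the bromide under buffered conditions that keep the allylic acetal.

Step 8
Reactants: 10 (2E)-6-bromo-1,1-dimethoxy-4,4-dimethylhex-2-ene; 4 2,4-dimethylpenta-1,4-dien-3-one
Product: 13 (2E,8Z)-1,1-dimethoxy-4,4,8,10-tetramethyl-9-(triisopropylsilyloxy)undeca-2,8,10-triene, via Grignard reagent 11 (not isolated), via bromomagnesium enolate 12 (not isolated)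
Conditions: Mg, THF, 40 °C; then CuBr·SMe2 (10 mol%), THF, −78 °C, slow addition of 4; then HMPA, i-Pr3SiOTf, −78 → 0 °C
Reagents that add atoms: triisopropylsilyl trifluoromethanesulfonate, CC(C)[Si](OS(=O)(=O)C(F)(F)F)(C(C)C)C(C)C
Why: Copper-catalysed 1,4-addition to one of the two identical enone termini goes through the s-cis enone, so oxygen and the new C1 methylene end up cis, and O-silylation fixes this (Z) tetrasubstituted enol ether (conjugate addition with enolate trapping); the symmetry of 4 removes any regiochemical question.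

Step 9
Reactants: 13 (2E,8Z)-1,1-dimethoxy-4,4,8,10-tetramethyl-9-(triisopropylsilyloxy)undeca-2,8,10-triene
Product: 14 (2E,8Z)-4,4,8,10-tetramethyl-9-(triisopropylsilyloxy)undeca-2,8,10-trienal
Conditions: pyridinium p-toluenesulfonate (5 mol%), acetone/H2O (10:1), 0 °C; used at once
Reagents that add atoms: water, O
Why: An allylic dimethyl acetal is hydrolysed by very mild acid much faster than a hindered triisopropylsilyl enol ether is protonated, so the (E)-enal should be released with the dienol ether intact (acetal hydrolysis).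

Step 10
Reactants: 14 (2E,8Z)-4,4,8,10-tetramethyl-9-(triisopropylsilyloxy)undeca-2,8,10-trienal
Product: 15 9-(triisopropylsilyloxy)-11-nordrim-8-ene-6α-carbaldehyde [(1S,4aS,8aS)-3,4a,8,8-tetramethyl-4-(triisopropylsilyloxy)-1,2,4a,5,6,7,8,8a-octahydronaphthalene-1-carbaldehyde]
Conditions: (R)-3,3-diphenyl-1-(2-methylphenyl)tetrahydro-1H,3H-pyrrolo[1,2-c][1,3,2]oxazaborole (20 mol%), bis(trifluoromethanesulfonyl)imide (Tf2NH, 18 mol%), CH2Cl2, −78 → −40 °C
Reagents that add atoms: none
Why: The protonated oxazaborolidine binds the formyl group of the (E)-enal and lowers its LUMO, so the 2-silyloxydiene C7=C8–C9(OSi)=C10 adds across C5=C6 in an asynchronous endo [4+2] cycloaddition (type 1 intramolecular Diels–Alder reaction) in which the C5–C10 bond between the nucleophilic enol ether carbon and the enal β-carbon leads and the C6–C7 bond follows, the polarity of both partners matching the regiochemistry the tether imposes. The closest known reaction types are oxazaborolidinium-catalysed enantioselective Diels–Alder reactions of 2-(triisopropylsilyloxy)dienes with enals and catalytic enantioselective intramolecular Diels–Alder reactions of trienals that give trans-fused bicycles. Ring A is closed through the C1–C4 tether as the six-membered tether ring (formally a 6-exo attack of C10 on C5), and ring B is the new cyclohexene of the cycloadduct (formally a 6-endo closure of C6 on C7). C5 and C10 are set trans by a chair-like tether in which the diene unit on C10 and the enal on C5 are both equatorial and the C10 methyl is axial, C6 (formyl α) follows from the (E)-enal and the endo position of the bound formyl group and is erased in step 11, and the absolute configuration follows from the catalyst, which leaves one face of the bound enal open. The step needs trans ring fusion, enantioface selectivity and a diene that can reach the dienophile: the (8Z) enol ether puts the tether on the outer diene position, the gem-dimethyl group at C4 folds the chain (Thorpe–Ingold effect), and early pyramidalisation at C10 relieves the strain of its inner methyl group.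

Step 11
Reactants: 15 9-(triisopropylsilyloxy)-11-nordrim-8-ene-6α-carbaldehyde
Product: 16 9-(triisopropylsilyloxy)-11-nordrim-8-en-6-one
Conditions: Cu(OAc)2 (20 mol%), 2,2'-bipyridine (20 mol%), 1,4-diazabicyclo[2.2.2]octane, O2 (1 atm), DMF, 40 °C
Reagents that add atoms: dioxygen, O=O
Why: Copper-catalysed aerobic oxygenation of the enolised α-branched aldehyde at C6 and C–C cleavage with loss of the formyl carbon as formic acid should leave the C6 ketone (oxidative deformylation), while the fully substituted silyl enol ether should survive the weakly basic medium.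

Step 12
Reactants: 16 9-(triisopropylsilyloxy)-11-nordrim-8-en-6-one
Product: 17 9-(triisopropylsilyloxy)-11-nordrim-8-en-6β-ol
Conditions: NaBH4, MeOH/THF, −40 → 0 °C
Reagents that add atoms: none
Why: Hydride attacks the C6 ketone from the α face because the β face is screened by the syn-axial methyl groups on C4 and C10, which should give the axial 6β-alcohol (substrate-controlled carbonyl reduction).

Step 13
Reactants: 17 9-(triisopropylsilyloxy)-11-nordrim-8-en-6β-ol
Product: 18 6β-hydroxy-11-nordrim-7-en-9-one
Conditions: Pd(OAc)2 (1.2 equiv), MeCN/CH2Cl2, 23 → 40 °C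
Reagents that add atoms: none
Why: Saegusa–Ito oxidation: the silyl enol ether is transferred to divalent palladium at C8, and β-hydride elimination towards the ring methylene C7 should give the conjugated trisubstituted enone in preference to the exocyclic isomer.

Step 14
Reactants: 18 6β-hydroxy-11-nordrim-7-en-9-one
Product: 19 9α-(1-tert-butoxyvinyl)-11-nordrim-7-ene-6β,9β-diol
Conditions: tert-butyl vinyl ether, t-BuLi, THF, −78 → 0 °C; then 18 (0.33 equiv), −78 → −40 °C; aq NH4Cl; crude product used directly
Reagents that add atoms: tert-butyl vinyl ether, C=COC(C)(C)C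
Why: 1-(tert-Butoxy)vinyllithium, a carboxyl anion equivalent made by α-lithiation of the vinyl ether, adds 1,2 to the enone carbonyl from the α face, anti to the axial C10 methyl on the neighbouring quaternary carbon, which sets C9 with OH β and the new carbon α (the first equivalent only deprotonates the 6-OH).

Step 15
Reactants: 19 9α-(1-tert-butoxyvinyl)-11-nordrim-7-ene-6β,9β-diol
Product: 20 tert-butyl 6β,9β-dihydroxydrim-7-en-11-oate
Conditions: O3, CH2Cl2/pyridine, −78 °C; then Me2S, −78 → 23 °C
Reagents that add atoms: ozone, [O-][O+]=O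
Why: Ozone reacts with the electron-rich 1-alkoxyvinyl group much faster than with the trisubstituted ring alkene flanked by two oxygenated carbons, and cleavage of the enol ether C=C gives the tert-butyl ester directly (ozonolysis of an enol ether to an ester).

Step 16
Reactants: 20 tert-butyl 6β,9β-dihydroxydrim-7-en-11-oate
Product: 22 tert-butyl 6β,9β-dihydroxy-12-oxodrim-7-en-11-oate, via allylic alcohol 21 (not isolated)
Conditions: SeO2 (2.2 equiv), 1,4-dioxane, 80 °C
Reagents that add atoms: selenium dioxide, O=[Se]=O
Why: Riley oxidation: the ene reaction of SeO2 at C7=C8 and a [2,3]-sigmatropic shift oxidise the only hydrogen-bearing allylic position on the more substituted alkene carbon, the C12 methyl, and the primary allylic alcohol is oxidised on to the enal under the same conditions.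

Step 17
Reactants: 22 tert-butyl 6β,9β-dihydroxy-12-oxodrim-7-en-11-oate; 23 (2E,4E,6E)-octa-2,4,6-trienoic acid
Product: 25 tert-butyl 9β-hydroxy-6β-[(2E,4E,6E)-octa-2,4,6-trienoyloxy]-12-oxodrim-7-en-11-oate, via mixed anhydride 24 (not isolated)
Conditions: 23, 2,4,6-trichlorobenzoyl chloride, Et3N, toluene, 23 °C; then 22, 4-(dimethylamino)pyridine, 23 → 40 °C
Reagents that add atoms: none
Why: Yamaguchi esterification through the mixed anhydride under nucleophilic catalysis should acylate the hindered axial 6β-hydroxyl, the tertiary 9-hydroxyl being unreactive and C6 keeping its configuration because its C–O bond is not broken.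

Step 18
Reactants: 25 tert-butyl 9β-hydroxy-6β-[(2E,4E,6E)-octa-2,4,6-trienoyloxy]-12-oxodrim-7-en-11-oate
Product: 26 9β-hydroxy-6β-[(2E,4E,6E)-octa-2,4,6-trienoyloxy]-12-oxodrim-7-en-11-oic acid [(1R,4R,4aS,8aS)-2-formyl-1-hydroxy-5,5,8a-trimethyl-4-[(2E,4E,6E)-octa-2,4,6-trienoyloxy]-1,4,4a,5,6,7,8,8a-octahydronaphthalene-1-carboxylic acid]
Conditions: CF3CO2H/CH2Cl2 (1:4), 0 → 23 °C
Reagents that add atoms: none
Why: Acidolysis of the tert-butyl ester with loss of isobutene frees the acid without base, so the C6 ester and the enal are not exposed to hydrolysis, and ionisation at the allylic C6 and C9 positions is disfavoured by the electron-poor enal double bond.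

**Compound list**
1 | methacrolein | C=C(C)C=O | starting material
2 | isopropenylmagnesium bromide | C=C(C)[Mg]Br | starting material
3 | 2,4-dimethylpenta-1,4-dien-3-ol | C=C(C)C(O)C(C)=C | intermediate
4 | 2,4-dimethylpenta-1,4-dien-3-one | C=C(C)C(=O)C(C)=C | intermediate
5 | methyl 3,3-dimethylpent-4-enoate | COC(=O)CC(C)(C)C=C | starting material
6 | methyl 3,3-dimethyl-4-oxobutanoate | COC(=O)CC(C)(C)C=O | intermediate
7 | methyl (4E)-3,3-dimethyl-6-oxohex-4-enoate | COC(=O)CC(C)(C)/C=C/C=O | intermediate
8 | methyl (4E)-6,6-dimethoxy-3,3-dimethylhex-4-enoate | COC(=O)CC(C)(C)/C=C/C(OC)OC | intermediate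
9 | (4E)-6,6-dimethoxy-3,3-dimethylhex-4-en-1-ol | OCCC(C)(C)/C=C/C(OC)OC | intermediate
10 | (2E)-6-bromo-1,1-dimethoxy-4,4-dimethylhex-2-ene | BrCCC(C)(C)/C=C/C(OC)OC | intermediate
11 | [(4E)-6,6-dimethoxy-3,3-dimethylhex-4-en-1-yl]magnesium bromide | Br[Mg]CCC(C)(C)/C=C/C(OC)OC | intermediate
12 | bromomagnesium (3Z,9E)-11,11-dimethoxy-2,4,8,8-tetramethylundeca-1,3,9-trien-3-olate | C=C(C)/C(O[Mg]Br)=C(\C)CCCC(C)(C)/C=C/C(OC)OC | intermediate
13 | (2E,8Z)-1,1-dimethoxy-4,4,8,10-tetramethyl-9-(triisopropylsilyloxy)undeca-2,8,10-triene | C=C(C)/C(O[Si](C(C)C)(C(C)C)C(C)C)=C(\C)CCCC(C)(C)/C=C/C(OC)OC | intermediate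
14 | (2E,8Z)-4,4,8,10-tetramethyl-9-(triisopropylsilyloxy)undeca-2,8,10-trienal | C=C(C)/C(O[Si](C(C)C)(C(C)C)C(C)C)=C(\C)CCCC(C)(C)/C=C/C=O | intermediate
15 | 9-(triisopropylsilyloxy)-11-nordrim-8-ene-6α-carbaldehyde | O=C[C@H]1CC(C)=C(O[Si](C(C)C)(C(C)C)C(C)C)[C@@]2(C)CCCC(C)(C)[C@H]12 | intermediate
16 | 9-(triisopropylsilyloxy)-11-nordrim-8-en-6-one | O=C1CC(C)=C(O[Si](C(C)C)(C(C)C)C(C)C)[C@@]2(C)CCCC(C)(C)[C@H]12 | intermediate
17 | 9-(triisopropylsilyloxy)-11-nordrim-8-en-6β-ol | O[C@@H]1CC(C)=C(O[Si](C(C)C)(C(C)C)C(C)C)[C@@]2(C)CCCC(C)(C)[C@H]12 | intermediate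
18 | 6β-hydroxy-11-nordrim-7-en-9-one | O[C@@H]1C=C(C)C(=O)[C@@]2(C)CCCC(C)(C)[C@H]12 | intermediate
19 | 9α-(1-tert-butoxyvinyl)-11-nordrim-7-ene-6β,9β-diol | O[C@@H]1C=C(C)[C@@](O)(C(=C)OC(C)(C)C)[C@@]2(C)CCCC(C)(C)[C@H]12 | intermediate
20 | tert-butyl 6β,9β-dihydroxydrim-7-en-11-oate (C11 on the α face) | O[C@@H]1C=C(C)[C@@](O)(C(=O)OC(C)(C)C)[C@@]2(C)CCCC(C)(C)[C@H]12 | intermediate
21 | tert-butyl 6β,9β,12-trihydroxydrim-7-en-11-oate | O[C@@H]1C=C(CO)[C@@](O)(C(=O)OC(C)(C)C)[C@@]2(C)CCCC(C)(C)[C@H]12 | intermediate
22 | tert-butyl 6β,9β-dihydroxy-12-oxodrim-7-en-11-oate | O[C@@H]1C=C(C=O)[C@@](O)(C(=O)OC(C)(C)C)[C@@]2(C)CCCC(C)(C)[C@H]12 | intermediate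
23 | (2E,4E,6E)-octa-2,4,6-trienoic acid | C/C=C/C=C/C=C/C(=O)O | starting material
24 | (2E,4E,6E)-octa-2,4,6-trienoic 2,4,6-trichlorobenzoic anhydride | C/C=C/C=C/C=C/C(=O)OC(=O)c1c(Cl)cc(Cl)cc1Cl | intermediate
25 | tert-butyl 9β-hydroxy-6β-[(2E,4E,6E)-octa-2,4,6-trienoyloxy]-12-oxodrim-7-en-11-oate | C/C=C/C=C/C=C/C(=O)O[C@@H]1C=C(C=O)[C@@](O)(C(=O)OC(C)(C)C)[C@@]2(C)CCCC(C)(C)[C@H]12 | intermediate
26 | 9β-hydroxy-6β-[(2E,4E,6E)-octa-2,4,6-trienoyloxy]-12-oxodrim-7-en-11-oic acid, (5S,6R,9R,10S) | C/C=C/C=C/C=C/C(=O)O[C@@H]1C=C(C=O)[C@@](O)(C(=O)O)[C@@]2(C)CCCC(C)(C)[C@H]12 | target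

**Step count and risks**
Total: 18 steps. Longest linear sequence: 16 steps (5 → 26, steps 3–18); the second branch is steps 1–2.

Steps most likely to fail:

1. Step 10 (key step). The congested C5–C10 bond may form too slowly, so that protodesilylation of the dienol ether or an uncatalysed background cyclisation takes over and enantioface control is lost. The fallback sets out from 14 and comes back at 15. Compound 14 is cyclised thermally without catalyst (toluene, 2,6-di-tert-butyl-4-methylphenol, 140 °C; thermal intramolecular Diels–Alder reaction) to the racemic trans-fused adduct F1. Condensation of F1 with (1R,2R)-N,N'-dimethyl-1,2-diphenylethane-1,2-diamine (MgSO4, Et2O) should give two diastereomeric imidazolidines, the imidazolidine of 15 F2 and the imidazolidine of ent-15 F3, which are separated by chromatography. Hydrolysis of F2 on wet silica gel returns 15 and the diamine.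

2. Step 11. Oxygenation may not stop at C6: the β,γ-unsaturated ketone can isomerise into conjugation or be oxidised further at C7, and the silyl enol ether may be lost under the basic aerobic copper conditions. The fallback sets out from 15 and comes back at 16. Compound 15 is condensed with piperidine (4 Å molecular sieves, benzene, 23 °C) to the piperidine enamine F4. Photo-oxygenation of F4 with singlet oxygen (O2, 5,10,15,20-tetraphenylporphyrin, visible light, CH2Cl2, −78 °C) should cleave the enamine C=C bond far faster than the silyl enol ether reacts, giving 16 and N-formylpiperidine.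

3. Step 16. The free secondary allylic 6-hydroxyl may be oxidised competitively, and the ene reaction at the hindered, inductively deactivated alkene may be slow under forcing conditions. The fallback sets out from 20 and comes back at 22. The C–H hydroxylation and the alcohol oxidation are separated: catalytic SeO2 with t-BuOOH (CH2Cl2, 23 °C) is stopped at the allylic alcohol 21, which is isolated. Then 2,2,6,6-tetramethylpiperidin-1-oxyl (cat.) with PhI(OAc)2 (CH2Cl2, 23 °C) oxidises only the primary allylic alcohol, since this oxidant does not touch the hindered secondary 6β-OH. This fallback makes no compound outside the compound list (F0).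

Further compounds
F1 | step 10 | racemic 9-(triisopropylsilyloxy)-11-nordrim-8-ene-6α-carbaldehyde (15 and its enantiomer) | O=C[C@H]1CC(C)=C(O[Si](C(C)C)(C(C)C)C(C)C)[C@@]2(C)CCCC(C)(C)[C@H]12.O=C[C@@H]1CC(C)=C(O[Si](C(C)C)(C(C)C)C(C)C)[C@]2(C)CCCC(C)(C)[C@@H]12
F2 | step 10 | (4R,5R)-1,3-dimethyl-4,5-diphenylimidazolidine formed at the formyl carbon of 15 | CN1[C@H](c2ccccc2)[C@@H](c2ccccc2)N(C)C1[C@H]3CC(C)=C(O[Si](C(C)C)(C(C)C)C(C)C)[C@@]4(C)CCCC(C)(C)[C@H]34
F3 | step 10 | (4R,5R)-1,3-dimethyl-4,5-diphenylimidazolidine formed at the formyl carbon of ent-15 | CN1[C@H](c2ccccc2)[C@@H](c2ccccc2)N(C)C1[C@@H]3CC(C)=C(O[Si](C(C)C)(C(C)C)C(C)C)[C@]4(C)CCCC(C)(C)[C@@H]34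
F4 | step 11 | 6-(piperidin-1-ylmethylidene)-9-(triisopropylsilyloxy)-11-nordrim-8-ene (enamine of 15) | C(=C1CC(C)=C(O[Si](C(C)C)(C(C)C)C(C)C)[C@@]2(C)CCCC(C)(C)[C@H]12)N1CCCCC1
F0 | step 16 | none | none
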